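I leave the reagent in this flask at 0.700 equiv and spend no more material on it, and I judge that from the reagent's own accounts.

the same everywhere: substrate 0.020 M
- ash: reagent 0.70 equiv; the very flask that is asked about, followed so far
- flask: reagent 0.700 equiv; time 6.0 h

ash run (percent of the substrate charged)

| time / h | target / % | side product / % |
|---|---|---|
| 0.200 | 17 | 0 |
| 0.667 | 31 | 4 |
| 1.00 | 39 | 0 |
| 1.50 | 49 | 0 |
| 2.50 | 59 | 0 |

(readings scatter by 2 percentage points)

- share of target in target plus side product at 3.0 min
- share of target in target plus side product at 6.0 h

- a species is counted by the substrate in it: one homo dimer counts as two
- on the list of suspects stand: substrate + reagent -> intermediate A; intermediate A <-> intermediate B; intermediate A <-> intermediate C; intermediate A -> target; reagent + intermediate C -> side product; 2 substrate -> homo dimer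

My bench rule is the **reagent budget**: the reagent charged, in percent of the substrate charged. Each target costs one reagent and each side product costs two, one on the way into intermediate A and one with intermediate C. At the last reading of the ash run, the same flask, the budget stands thus:

budget = 70.0%

left = 70.0% − 59% − 2 × 0% = 11.0%

Intermediates may hold some of that remainder, so it is the most the free reagent can be, and it carries the scatter of the readings. If every bit of it went to side product, at two reagents each, with target standing at its reading, this flask's share of target at 6.0 h would be

59% / (59% + 11.0% / 2) = 91.5%

That is my floor at 6.0 h, an estimate; it does not reach 3.0 min, which lies before that reading. The rule has a border, found from the charge: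

[reagent] / [substrate] = 0.0140 M / 0.020 M = 0.700

Below a ratio of one, reagent is by the charge the limiting reagent, and this flask sits there. Past one, the charge holds reagent beyond the one per substrate of the first step, so at the same target the remainder widens and the floor drops. The homo dimer among the suspects can take substrate from that first step, so this ratio tells what the charge allows, not which of the two runs out first in this flask.

The forecast gives 99% (93% to 100%) at 3.0 min and 97% (92% to 100%) at 6.0 h, holding that “reagent is running out, so little more should form late”. Its low end at 6.0 h lies just above my floor.

    substrate + reagent → intermediate A (k = 1.10 L mol⁻¹ s⁻¹)
    intermediate A ⇌ intermediate B (K = 1.90, k = 0.00240 s⁻¹)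
    intermediate A ⇌ intermediate C (K = 0.590, k = 0.00220 s⁻¹)
    intermediate A → target (k = 9.20 × 10⁻⁴ s⁻¹)
    reagent + intermediate C → side product (k = 0.0510 L mol⁻¹ s⁻¹)
    2 substrate → homo dimer (k = 0.210 L mol⁻¹ s⁻¹)

The flask gives 96.6% and 97.9%, and at 6.00 h target and side product have spent 68.6% of the 70.0% budget. As charged, intermediate C has a half-life of 0.27 h towards side product against 0.21 h for intermediate A towards target, but at 0.600 h reagent stands at 3.42% of its charge, which stretches the first to 7.89 h. A share under 92% appears in the neighbour flask with 1.20 equiv: of its 120% budget, 95.5% is spent, 20% of its reagent charge remains, side product reaches 12.9%, and the share is 84.3%.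

The earlier runs and the new flask were generated by integration with made-up constants, noise included.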